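**Retrosynthetic overview**
1. The target is epiafzelechin-(4β→8)-ent-epiafzelechin-(4α→8)-epiafzelechin (upper unit 2R,3R,4R; middle unit 2S,3S,4R; lower unit 2R,3R); all nine benzyl ethers and two acetates come off last.
2. The upper C4–C8 bond is cut to a C4-activated (2R,3R) monomer plus a middle–lower dimer; the lower C4–C8 bond is cut to a C4-activated (2S,3S) monomer plus the (2R,3R) monomer. Both bonds form 3,4-trans by substrate control.
3. Both enantiomeric 2,3-cis monomers come from one racemic flavan-3-one by a new catalyst-controlled dynamic kinetic resolution (transfer hydrogenation with the (R,R)- or the (S,S)-catalyst, C2 epimerising in the flask).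
4. The racemic ketone comes from a chalcone: ring C is closed onto preformed rings A and B (flav-3-ene), then hydroboration–oxidation and alcohol oxidation.
5. Order of formation: ring C of the monomer (step 3), then the lower interflavan bond (step 12), then the upper interflavan bond (step 13).

Assumption: the absolute sense of the new reduction (steps 6 and 7) is the one predicted by the usual outer-sphere model; it is checked by the optical rotation of 12 against 5,7,4'-tri-O-benzyl-(−)-epiafzelechin, and a reversed sense would only exchange the two catalyst antipodes, which are both used anyway.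

**Route**

Step 1
Reactants: 1 2',4',6'-trihydroxyacetophenone
Product: 2 1-[2,4-bis(benzyloxy)-6-hydroxyphenyl]ethanone
Conditions: BnBr (2.1 equiv), K2CO3 (2.2 equiv), DMF, 0 °C to rt
Reagents that add atoms: benzyl bromide, BrCc1ccccc1
Why: Williamson ether synthesis, in which the phenol hydrogen-bonded to the acetyl carbonyl is the least nucleophilic and stays free after the other two are benzylated.

Step 2
Reactants: 2 1-[2,4-bis(benzyloxy)-6-hydroxyphenyl]ethanone; 3 4-(benzyloxy)benzaldehyde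
Product: 5 (E)-1-[2,4-bis(benzyloxy)-6-hydroxyphenyl]-3-[4-(benzyloxy)phenyl]prop-2-en-1-one, via aldol adduct 4 (not isolated)
Conditions: KOH (50% aq.), EtOH/THF, rt, 48 h
Reagents that add atoms: none
Why: Claisen–Schmidt aldol condensation, in which E1cB loss of water gives the thermodynamically favoured E-enone.

Step 3
Reactants: 5 (E)-1-[2,4-bis(benzyloxy)-6-hydroxyphenyl]-3-[4-(benzyloxy)phenyl]prop-2-en-1-one
Product: 7 racemic 5,7-bis(benzyloxy)-2-[4-(benzyloxy)phenyl]-2H-chromene, via allylic alcohol 6 (not isolated)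
Conditions: NaBH4 (2 equiv), THF/EtOH (1:1), 0 °C then reflux
Reagents that add atoms: none
Why: Reductive cyclisation of a 2'-hydroxychalcone, in which 1,2-reduction of the enone is followed by loss of water from the ortho-hydroxy cinnamyl alcohol and ring closure to the 2H-chromene, with C2 formed as a racemate.

Step 4
Reactants: 7 racemic 5,7-bis(benzyloxy)-2-[4-(benzyloxy)phenyl]-2H-chromene
Product: 9 racemic 2,3-trans-5,7-bis(benzyloxy)-2-[4-(benzyloxy)phenyl]chroman-3-ol, via C3 alkylborane 8 (not isolated)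
Conditions: BH3·THF (2 equiv), THF, 0 °C to rt; then 3 M NaOH, 30% H2O2, 0 °C to rt
Reagents that add atoms: hydrogen peroxide, OO
Why: Brown hydroboration–oxidation, in which boron adds to C3 (β to the electron-rich styrene-type ring A) on the face opposite the 2-aryl group and oxidation with retention gives the 2,3-trans alcohol.

Step 5
Reactants: 9 racemic 2,3-trans-5,7-bis(benzyloxy)-2-[4-(benzyloxy)phenyl]chroman-3-ol
Product: 10 racemic 5,7-bis(benzyloxy)-2-[4-(benzyloxy)phenyl]chroman-3-one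
Conditions: Dess–Martin periodinane (1.3 equiv), CH2Cl2, 0 °C to rt
Reagents that add atoms: none
Why: Dess–Martin oxidation is neutral and mild enough for the benzyl ethers and the enolisable flavan-3-one, and the material is racemic, so no stereochemistry is at stake.

Step 6
Reactants: 10 racemic 5,7-bis(benzyloxy)-2-[4-(benzyloxy)phenyl]chroman-3-one
Product: 12 (2R,3R)-5,7-bis(benzyloxy)-2-[4-(benzyloxy)phenyl]chroman-3-ol, via (2R)-ketone 11 (not isolated)
Conditions: RuCl[(R,R)-TsDPEN](p-cymene) (2 mol %), HCO2H/Et3N (1:3, 5 equiv HCO2H), DMF, 40 °C, Ar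
Reagents that add atoms: none
Why: Proposed new method: dynamic kinetic resolution of a racemic flavan-3-one by asymmetric transfer hydrogenation, a substrate class on which this reactivity has not been shown, should work because the C2–H (benzylic, α to the ketone and to the ring oxygen) is acidic enough for the amine-rich formate buffer to epimerise C2 by reversible deprotonation faster than reduction, so the (2S)-half of 10 is funnelled into the matched (2R)-ketone 11, to which the hydride/N–H pair of the divalent ruthenium catalyst delivers H−/H+ through the six-membered outer-sphere transition state on the carbonyl face opposite the 2-aryl group (hence 2,3-cis, with C2 fixed as R and C3 set as R); closest known reaction type: Noyori–Ikariya transfer hydrogenation with dynamic kinetic resolution of racemic 2-arylcycloalkanones and α-substituted β-keto esters to cis alcohols.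

Step 7
Reactants: 10 racemic 5,7-bis(benzyloxy)-2-[4-(benzyloxy)phenyl]chroman-3-one
Product: 14 (2S,3S)-5,7-bis(benzyloxy)-2-[4-(benzyloxy)phenyl]chroman-3-ol, via (2S)-ketone 13 (not isolated)
Conditions: RuCl[(S,S)-TsDPEN](p-cymene) (2 mol %), HCO2H/Et3N (1:3, 5 equiv HCO2H), DMF, 40 °C, Ar
Reagents that add atoms: none
Why: Proposed new method: the mirror-image run of step 6, in which the same amine-mediated C2 epimerisation funnels the (2R)-half of 10 into the (2S)-ketone 13 that is matched to the (S,S)-catalyst, and outer-sphere hydride delivery anti to the 2-aryl group sets C2 and C3 as S (the ent-epiafzelechin series); closest known reaction type: Noyori–Ikariya transfer hydrogenation with dynamic kinetic resolution of racemic 2-arylcycloalkanones to cis alcohols.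

Step 8
Reactants: 14 (2S,3S)-5,7-bis(benzyloxy)-2-[4-(benzyloxy)phenyl]chroman-3-ol
Product: 16 (2S,3S,4R)-5,7-bis(benzyloxy)-2-[4-(benzyloxy)phenyl]-4-(2-ethoxyethoxy)chroman-3-ol, via flavan-4-yl cation 15 (not isolated)
Conditions: DDQ (2.0 equiv), 2-ethoxyethanol (5 equiv), CH2Cl2, rt
Reagents that add atoms: 2-ethoxyethanol, CCOCCO
Why: DDQ benzylic oxidation, in which hydride abstraction at C4 is favoured by the 5,7-dialkoxy ring A and the alcohol traps the cation anti to the 3-OH (3,4-trans); this centre is ionised again in step 12.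

Step 9
Reactants: 16 (2S,3S,4R)-5,7-bis(benzyloxy)-2-[4-(benzyloxy)phenyl]-4-(2-ethoxyethoxy)chroman-3-ol
Product: 17 (2S,3S,4R)-5,7-bis(benzyloxy)-2-[4-(benzyloxy)phenyl]-4-(2-ethoxyethoxy)chroman-3-yl acetate
Conditions: Ac2O, DMAP (cat.), pyridine, rt
Reagents that add atoms: acetic anhydride, CC(=O)OC(C)=O
Why: DMAP-catalysed acylation under basic conditions leaves the acid-labile C4 ether untouched, and the 3-acetate later shields one face of the C4 cation.

Step 10
Reactants: 12 (2R,3R)-5,7-bis(benzyloxy)-2-[4-(benzyloxy)phenyl]chroman-3-ol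
Product: 19 (2R,3R,4S)-5,7-bis(benzyloxy)-2-[4-(benzyloxy)phenyl]-4-(2-ethoxyethoxy)chroman-3-ol, via flavan-4-yl cation 18 (not isolated)
Conditions: DDQ (2.0 equiv), 2-ethoxyethanol (5 equiv), CH2Cl2, rt
Reagents that add atoms: 2-ethoxyethanol, CCOCCO
Why: DDQ benzylic oxidation as in step 8, in the enantiomeric series, with the alcohol entering anti to the 3-OH.

Step 11
Reactants: 19 (2R,3R,4S)-5,7-bis(benzyloxy)-2-[4-(benzyloxy)phenyl]-4-(2-ethoxyethoxy)chroman-3-ol
Product: 20 (2R,3R,4S)-5,7-bis(benzyloxy)-2-[4-(benzyloxy)phenyl]-4-(2-ethoxyethoxy)chroman-3-yl acetate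
Conditions: Ac2O, DMAP (cat.), pyridine, rt
Reagents that add atoms: acetic anhydride, CC(=O)OC(C)=O
Why: DMAP-catalysed acylation as in step 9.

Step 12
Reactants: 17 (2S,3S,4R)-5,7-bis(benzyloxy)-2-[4-(benzyloxy)phenyl]-4-(2-ethoxyethoxy)chroman-3-yl acetate (1.0 equiv); 12 (2R,3R)-5,7-bis(benzyloxy)-2-[4-(benzyloxy)phenyl]chroman-3-ol (3.0 equiv; excess recovered)
Product: 22 3-O-acetyl-5,7,4'-tri-O-benzyl-ent-epiafzelechin-(4α→8)-5,7,4'-tri-O-benzylepiafzelechin (middle unit 2S,3S,4S; lower unit 2R,3R), via flavan-4-yl cation 21 (not isolated)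
Conditions: TMSOTf (0.2 equiv), CH2Cl2, −78 °C
Reagents that add atoms: none
Why: Lewis-acid-catalysed Friedel–Crafts-type arylation of a flavan-4-yl cation, in which the more nucleophilic C8 of 12 attacks the cation anti to the pseudo-axial 3-acetoxy group and gives the 3,4-trans (4α in the ent series) C4–C8 bond.

Step 13
Reactants: 20 (2R,3R,4S)-5,7-bis(benzyloxy)-2-[4-(benzyloxy)phenyl]-4-(2-ethoxyethoxy)chroman-3-yl acetate (1.0 equiv); 22 3-O-acetyl-5,7,4'-tri-O-benzyl-ent-epiafzelechin-(4α→8)-5,7,4'-tri-O-benzylepiafzelechin (2.0 equiv; excess recovered)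
Product: 24 3-O-acetyl-5,7,4'-tri-O-benzylepiafzelechin-(4β→8)-3-O-acetyl-5,7,4'-tri-O-benzyl-ent-epiafzelechin-(4α→8)-5,7,4'-tri-O-benzylepiafzelechin (upper 2R,3R,4R; middle 2S,3S,4R; lower 2R,3R), via flavan-4-yl cation 23 (not isolated)
Conditions: TMSOTf (0.2 equiv), CH2Cl2, −78 °C
Reagents that add atoms: none
Why: The same Friedel–Crafts-type flavan-4-yl cation arylation, in which the only free C8 of dimer 22 (on its middle unit) is its most nucleophilic site and attacks anti to the 3-acetoxy group to give the 3,4-trans (4β) bond.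

Step 14
Reactants: 24 3-O-acetyl-5,7,4'-tri-O-benzylepiafzelechin-(4β→8)-3-O-acetyl-5,7,4'-tri-O-benzyl-ent-epiafzelechin-(4α→8)-5,7,4'-tri-O-benzylepiafzelechin
Product: 25 5,7,4'-tri-O-benzylepiafzelechin-(4β→8)-5,7,4'-tri-O-benzyl-ent-epiafzelechin-(4α→8)-5,7,4'-tri-O-benzylepiafzelechin
Conditions: NaOMe (0.3 equiv), MeOH/THF (1:1), 40 °C
Reagents that add atoms: none
Why: Zemplén transesterification removes both acetates under basic conditions that cannot ionise the acid-labile interflavan bonds or epimerise any centre.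

Step 15
Reactants: 25 5,7,4'-tri-O-benzylepiafzelechin-(4β→8)-5,7,4'-tri-O-benzyl-ent-epiafzelechin-(4α→8)-5,7,4'-tri-O-benzylepiafzelechin
Product: 26 epiafzelechin-(4β→8)-ent-epiafzelechin-(4α→8)-epiafzelechin (target CNP0191553.2)
Conditions: H2 (1 atm), Pd(OH)2/C (20 wt %), THF/MeOH/H2O (20:1:1), rt; filtration, Sephadex LH-20, lyophilisation
Reagents that add atoms: none
Why: Catalytic hydrogenolysis cleaves all nine aryl benzyl ethers under neutral conditions, and the doubly benzylic interflavan C–C bonds and all eight stereocentres are left unchanged when the reaction is stopped at full debenzylation.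

**Compound list**
Racemates with defined relative configuration are written as the 1:1 pair of enantiomers joined by a dot.

1 | 2',4',6'-trihydroxyacetophenone | CC(=O)c1c(O)cc(O)cc1O | starting material
2 | 1-[2,4-bis(benzyloxy)-6-hydroxyphenyl]ethanone | CC(=O)c1c(O)cc(OCc2ccccc2)cc1OCc1ccccc1 | intermediate
3 | 4-(benzyloxy)benzaldehyde | O=Cc1ccc(OCc2ccccc2)cc1 | starting material
4 | racemic 1-[2,4-bis(benzyloxy)-6-hydroxyphenyl]-3-[4-(benzyloxy)phenyl]-3-hydroxypropan-1-one (aldol adduct) | O=C(CC(O)c1ccc(OCc2ccccc2)cc1)c1c(O)cc(OCc2ccccc2)cc1OCc1ccccc1 | intermediate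
5 | (E)-1-[2,4-bis(benzyloxy)-6-hydroxyphenyl]-3-[4-(benzyloxy)phenyl]prop-2-en-1-one (chalcone) | O=C(/C=C/c1ccc(OCc2ccccc2)cc1)c1c(O)cc(OCc2ccccc2)cc1OCc1ccccc1 | intermediate
6 | racemic 3,5-bis(benzyloxy)-2-[(E)-3-[4-(benzyloxy)phenyl]-1-hydroxyprop-2-en-1-yl]phenol (allylic alcohol) | OC(/C=C/c1ccc(OCc2ccccc2)cc1)c1c(O)cc(OCc2ccccc2)cc1OCc1ccccc1 | intermediate
7 | racemic 5,7-bis(benzyloxy)-2-[4-(benzyloxy)phenyl]-2H-chromene (flav-3-ene) | c1ccccc1COc1ccc(C2C=Cc3c(OCc4ccccc4)cc(OCc4ccccc4)cc3O2)cc1 | intermediate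
8 | racemic [2,3-trans-5,7-bis(benzyloxy)-2-[4-(benzyloxy)phenyl]chroman-3-yl]borane | c1ccccc1COc1ccc([C@H]2Oc3cc(OCc4ccccc4)cc(OCc4ccccc4)c3C[C@@H]2B)cc1.c1ccccc1COc1ccc([C@@H]2Oc3cc(OCc4ccccc4)cc(OCc4ccccc4)c3C[C@H]2B)cc1 | intermediate
9 | racemic 2,3-trans-5,7-bis(benzyloxy)-2-[4-(benzyloxy)phenyl]chroman-3-ol [(2R,3S) and (2S,3R)] | c1ccccc1COc1ccc([C@H]2Oc3cc(OCc4ccccc4)cc(OCc4ccccc4)c3C[C@@H]2O)cc1.c1ccccc1COc1ccc([C@@H]2Oc3cc(OCc4ccccc4)cc(OCc4ccccc4)c3C[C@H]2O)cc1 | intermediate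
10 | racemic 5,7-bis(benzyloxy)-2-[4-(benzyloxy)phenyl]chroman-3-one | c1ccccc1COc1ccc(C2Oc3cc(OCc4ccccc4)cc(OCc4ccccc4)c3CC2=O)cc1 | intermediate
11 | (2R)-5,7-bis(benzyloxy)-2-[4-(benzyloxy)phenyl]chroman-3-one (ketone enantiomer matched to the (R,R)-catalyst, replenished in the flask by C2 epimerisation) | c1ccccc1COc1ccc([C@H]2Oc3cc(OCc4ccccc4)cc(OCc4ccccc4)c3CC2=O)cc1 | intermediate
12 | (2R,3R)-5,7-bis(benzyloxy)-2-[4-(benzyloxy)phenyl]chroman-3-ol (5,7,4'-tri-O-benzylepiafzelechin) | c1ccccc1COc1ccc([C@H]2Oc3cc(OCc4ccccc4)cc(OCc4ccccc4)c3C[C@H]2O)cc1 | intermediate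
13 | (2S)-5,7-bis(benzyloxy)-2-[4-(benzyloxy)phenyl]chroman-3-one (ketone enantiomer matched to the (S,S)-catalyst, replenished in the flask by C2 epimerisation) | c1ccccc1COc1ccc([C@@H]2Oc3cc(OCc4ccccc4)cc(OCc4ccccc4)c3CC2=O)cc1 | intermediate
14 | (2S,3S)-5,7-bis(benzyloxy)-2-[4-(benzyloxy)phenyl]chroman-3-ol (5,7,4'-tri-O-benzyl-ent-epiafzelechin) | c1ccccc1COc1ccc([C@@H]2Oc3cc(OCc4ccccc4)cc(OCc4ccccc4)c3C[C@@H]2O)cc1 | intermediate
15 | (2S,3S)-5,7-bis(benzyloxy)-2-[4-(benzyloxy)phenyl]-3-hydroxychroman-4-ylium (C4 cation) | c1ccccc1COc1ccc([C@@H]2Oc3cc(OCc4ccccc4)cc(OCc4ccccc4)c3[CH+][C@@H]2O)cc1 | intermediate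
16 | (2S,3S,4R)-5,7-bis(benzyloxy)-2-[4-(benzyloxy)phenyl]-4-(2-ethoxyethoxy)chroman-3-ol | c1ccccc1COc1ccc([C@@H]2Oc3cc(OCc4ccccc4)cc(OCc4ccccc4)c3[C@@H](OCCOCC)[C@@H]2O)cc1 | intermediate
17 | (2S,3S,4R)-5,7-bis(benzyloxy)-2-[4-(benzyloxy)phenyl]-4-(2-ethoxyethoxy)chroman-3-yl acetate | c1ccccc1COc1ccc([C@@H]2Oc3cc(OCc4ccccc4)cc(OCc4ccccc4)c3[C@@H](OCCOCC)[C@@H]2OC(C)=O)cc1 | intermediate
18 | (2R,3R)-5,7-bis(benzyloxy)-2-[4-(benzyloxy)phenyl]-3-hydroxychroman-4-ylium (C4 cation) | c1ccccc1COc1ccc([C@H]2Oc3cc(OCc4ccccc4)cc(OCc4ccccc4)c3[CH+][C@H]2O)cc1 | intermediate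
19 | (2R,3R,4S)-5,7-bis(benzyloxy)-2-[4-(benzyloxy)phenyl]-4-(2-ethoxyethoxy)chroman-3-ol | c1ccccc1COc1ccc([C@H]2Oc3cc(OCc4ccccc4)cc(OCc4ccccc4)c3[C@H](OCCOCC)[C@H]2O)cc1 | intermediate
20 | (2R,3R,4S)-5,7-bis(benzyloxy)-2-[4-(benzyloxy)phenyl]-4-(2-ethoxyethoxy)chroman-3-yl acetate | c1ccccc1COc1ccc([C@H]2Oc3cc(OCc4ccccc4)cc(OCc4ccccc4)c3[C@H](OCCOCC)[C@H]2OC(C)=O)cc1 | intermediate
21 | (2S,3S)-3-acetoxy-5,7-bis(benzyloxy)-2-[4-(benzyloxy)phenyl]chroman-4-ylium (C4 cation) | c1ccccc1COc1ccc([C@@H]2Oc3cc(OCc4ccccc4)cc(OCc4ccccc4)c3[CH+][C@@H]2OC(C)=O)cc1 | intermediate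
22 | 3-O-acetyl-5,7,4'-tri-O-benzyl-ent-epiafzelechin-(4α→8)-5,7,4'-tri-O-benzylepiafzelechin (middle unit 2S,3S,4S with the C4 aryl trans to the 3-acetoxy group; lower unit 2R,3R) | c1c(OCc2ccccc2)cc(OCc2ccccc2)c2c1O[C@@H](c1ccc(OCc3ccccc3)cc1)[C@@H](OC(C)=O)[C@@H]2c1c(OCc2ccccc2)cc(OCc2ccccc2)c2c1O[C@H](c1ccc(OCc3ccccc3)cc1)[C@H](O)C2 | intermediate
23 | (2R,3R)-3-acetoxy-5,7-bis(benzyloxy)-2-[4-(benzyloxy)phenyl]chroman-4-ylium (C4 cation) | c1ccccc1COc1ccc([C@H]2Oc3cc(OCc4ccccc4)cc(OCc4ccccc4)c3[CH+][C@H]2OC(C)=O)cc1 | intermediate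
24 | 3-O-acetyl-5,7,4'-tri-O-benzylepiafzelechin-(4β→8)-3-O-acetyl-5,7,4'-tri-O-benzyl-ent-epiafzelechin-(4α→8)-5,7,4'-tri-O-benzylepiafzelechin (upper 2R,3R,4R; middle 2S,3S,4R; lower 2R,3R) | c1ccccc1COc1ccc([C@H]2Oc3cc(OCc4ccccc4)cc(OCc4ccccc4)c3[C@H](c3c(OCc4ccccc4)cc(OCc4ccccc4)c4c3O[C@@H](c3ccc(OCc5ccccc5)cc3)[C@@H](OC(C)=O)[C@@H]4c3c(OCc4ccccc4)cc(OCc4ccccc4)c4c3O[C@H](c3ccc(OCc5ccccc5)cc3)[C@H](O)C4)[C@H]2OC(C)=O)cc1 | intermediate
25 | 5,7,4'-tri-O-benzylepiafzelechin-(4β→8)-5,7,4'-tri-O-benzyl-ent-epiafzelechin-(4α→8)-5,7,4'-tri-O-benzylepiafzelechin (upper 2R,3R,4R; middle 2S,3S,4R; lower 2R,3R; three free 3-OH) | c1ccccc1COc1ccc([C@H]2Oc3cc(OCc4ccccc4)cc(OCc4ccccc4)c3[C@H](c3c(OCc4ccccc4)cc(OCc4ccccc4)c4c3O[C@@H](c3ccc(OCc5ccccc5)cc3)[C@@H](O)[C@@H]4c3c(OCc4ccccc4)cc(OCc4ccccc4)c4c3O[C@H](c3ccc(OCc5ccccc5)cc3)[C@H](O)C4)[C@H]2O)cc1 | intermediate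
26 | epiafzelechin-(4β→8)-ent-epiafzelechin-(4α→8)-epiafzelechin (upper 2R,3R,4R; middle 2S,3S,4R; lower 2R,3R) | Oc1ccc([C@H]2Oc3cc(O)cc(O)c3[C@H](c3c(O)cc(O)c4c3O[C@@H](c3ccc(O)cc3)[C@@H](O)[C@@H]4c3c(O)cc(O)c4c3O[C@H](c3ccc(O)cc3)[C@H](O)C4)[C@H]2O)cc1 | target

**Totals and risks**

Total step count: 15. Longest linear sequence: 12 steps (1, 2, 3, 4, 5, 7, 8, 9, 12, 13, 14, 15).

The three steps most likely to fail:

1. Step 6 (and its mirror-image twin, step 7), the proposed new dynamic kinetic resolution. C2 epimerisation may be too slow in the formate buffer, which would give a plain kinetic resolution. The catalyst may also discriminate poorly on a ketone flanked by two sp3 carbons, or show the opposite sense. The fallback uses known chemistry and sets out from ketone 10. Reduction with LiBH(s-Bu)3 in THF at −78 °C delivers hydride anti to the 2-aryl group and gives racemic 2,3-cis-5,7-bis(benzyloxy)-2-[4-(benzyloxy)phenyl]chroman-3-ol F1. Preparative chiral SFC on an amylose tris(3,5-dimethylphenylcarbamate) phase then separates F1 into its enantiomers, and the route is rejoined at 12 and 14 (replacing steps 6 and 7). Both antipodes are needed, so little is wasted; surplus 14 can be oxidised back to 10 and recycled.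

2. Step 13, the coupling of a dimeric nucleophile. C6 of the lower or middle unit may compete with C8 of the middle unit, the reaction may be slow for steric reasons, and the acid may cleave the interflavan bond already present. The fallback reverses the assembly with orthogonal thio/oxy activation and sets out from 17, 20 and 12. Acetate 17 and 2,6-dimethylbenzenethiol with BF3·OEt2 in CH2Cl2 at −78 °C give (2S,3R,4R)-5,7-bis(benzyloxy)-2-[4-(benzyloxy)phenyl]-4-[(2,6-dimethylphenyl)sulfanyl]chroman-3-yl acetate F2 (2,3-cis, 3,4-trans; the C3 descriptor changes only because sulfur outranks oxygen). F2 (3 equiv) serves as the C8 nucleophile toward 20 under BF3·OEt2 at −78 °C, where the thioether is inert. This gives 3-O-acetyl-5,7,4'-tri-O-benzylepiafzelechin-(4β→8)-3-O-acetyl-5,7,4'-tri-O-benzyl-4α-[(2,6-dimethylphenyl)sulfanyl]-ent-epiafzelechin F3. Thiophilic activation of F3 with AgBF4 in CH2Cl2/THF at −40 °C in the presence of monomer 12 (3 equiv) forms the lower bond last and rejoins the route at 24. In that last coupling the only nucleophile is the monomer 12, which reacts at its C8.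

3. Step 3, the reductive cyclisation. Conjugate reduction or over-reduction of the chalcone can compete, and the electron-rich flav-3-ene is sensitive. The fallback closes ring C before reduction and sets out from chalcone 5. NaOAc in refluxing EtOH gives, by oxa-Michael cyclisation, racemic 5,7-bis(benzyloxy)-2-[4-(benzyloxy)phenyl]chroman-4-one F4. NaBH4 in MeOH/THF at 0 °C gives racemic 2,4-cis-5,7-bis(benzyloxy)-2-[4-(benzyloxy)phenyl]chroman-4-ol F5. Dehydration with catalytic PPTS in toluene at 80 °C over 4 Å molecular sieves rejoins the route at flav-3-ene 7.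

**Further compounds**
F1 | step 6 | racemic 2,3-cis-5,7-bis(benzyloxy)-2-[4-(benzyloxy)phenyl]chroman-3-ol (1:1 mixture of the 2R,3R and 2S,3S enantiomers) | c1ccccc1COc1ccc([C@H]2Oc3cc(OCc4ccccc4)cc(OCc4ccccc4)c3C[C@H]2O)cc1.c1ccccc1COc1ccc([C@@H]2Oc3cc(OCc4ccccc4)cc(OCc4ccccc4)c3C[C@@H]2O)cc1
F2 | step 13 | (2S,3R,4R)-5,7-bis(benzyloxy)-2-[4-(benzyloxy)phenyl]-4-[(2,6-dimethylphenyl)sulfanyl]chroman-3-yl acetate | c1ccccc1COc1ccc([C@@H]2Oc3cc(OCc4ccccc4)cc(OCc4ccccc4)c3[C@@H](Sc3c(C)cccc3C)[C@@H]2OC(C)=O)cc1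
F3 | step 13 | 3-O-acetyl-5,7,4'-tri-O-benzylepiafzelechin-(4β→8)-3-O-acetyl-5,7,4'-tri-O-benzyl-4α-[(2,6-dimethylphenyl)sulfanyl]-ent-epiafzelechin | c1ccccc1COc1ccc([C@H]2Oc3cc(OCc4ccccc4)cc(OCc4ccccc4)c3[C@H](c3c(OCc4ccccc4)cc(OCc4ccccc4)c4c3O[C@@H](c3ccc(OCc5ccccc5)cc3)[C@@H](OC(C)=O)[C@@H]4Sc3c(C)cccc3C)[C@H]2OC(C)=O)cc1
F4 | step 3 | racemic 5,7-bis(benzyloxy)-2-[4-(benzyloxy)phenyl]chroman-4-one | c1ccccc1COc1ccc(C2CC(=O)c3c(OCc4ccccc4)cc(OCc4ccccc4)cc3O2)cc1
F5 | step 3 | racemic 2,4-cis-5,7-bis(benzyloxy)-2-[4-(benzyloxy)phenyl]chroman-4-ol | c1ccccc1COc1ccc([C@@H]2C[C@H](O)c3c(OCc4ccccc4)cc(OCc4ccccc4)cc3O2)cc1.c1ccccc1COc1ccc([C@H]2C[C@@H](O)c3c(OCc4ccccc4)cc(OCc4ccccc4)cc3O2)cc1
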